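Start with the easy step: J takes up G and gives D and E. D and Q go on the same way: J + G ⇌ E + D, D + G ⇌ E + Q, Q + G ⇌ E + X.

| flask | J | G | remark | time |
|---|---|---|---|---|
| north | 0.050 M | 0.025 M | the very flask that is asked about, followed so far |  |
| south | 0.034 M | 0.025 M | run made earlier |  |
| flask | 0.050 M | 0.0250 M |  | 10 d |

| run | time / d | J / % | D / % | Q / % |
|---|---|---|---|---|
| north | 0.833 | 59.4 | 35.3 | 5.5 |
| north | 1.67 | 58.3 | 35.3 | 5.0 |
| north | 2.50 | 59.4 | 35.8 | 5.6 |
| north | 3.00 | 58.3 | 35.3 | 5.3 |
| south | 0.833 | 45.1 | 42.7 | 11.0 |
| south | 2.50 | 44.5 | 42.7 | 10.5 |
| south | 5.00 | 45.7 | 42.9 | 10.9 |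
| south | 8.00 | 46.2 | 42.9 | 10.0 |

(scatter of a reading: 0.5 percentage points)

1. the state of affairs at 10 d: stopped, and by what, or still going (G has run out first / all of J has reacted / forward and back rates have come level / it is still moving)
2. how much of the J has reacted by 10 d
3. how much D there is at 10 d, in percent of the J charged
4. how much Q there is at 10 d, in percent of the J charged

- reactions considered so far: Q + G <-> E + X; D + G <-> E + Q; J + G <-> E + D
- the reaction counts as stopped when no species that holds the J changes by six tenths of a point or more over the second half of the time

What do the runs show? Flat lines. South, the longer run, reads J 45.1% at 0.833 d and 46.2% at 8.00 d, and a reading scatters by 0.5 percentage points.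

What stopped them? Either G ran short, or forward and back rates came level.

Can you tell which without [G]? I try. At level rates, [D][E]/([J][G]) and [Q][E]/([D][G]) each stay constant. Divide the second by the first and [E]/[G] drops out. That leaves [J][Q]/([D][D]), and percentages of the J charged serve as well as concentrations.

Your numbers? North's means are J 58.9%, D 35.4% and Q 5.35%, which gives 0.251. South's means are J 45.4%, D 42.8% and Q 10.6%, which gives 0.263.

But those differ. Every reading behind them scatters by 0.5 points, so I read that gap as scatter.

And a stall for lack of G? The quotient can't exclude that, since one-way steps stalled without G can give a like value. So I count G, in points of the J charged, with X taken as what J, D and Q lack of the whole. South was charged 73.5% of G, and D, Q and X took up 67.7%, which leaves 5.9 points. North, by the same count, leaves 2.8 points. So G remains in both runs, and I take it that forward and back rates came level. I keep the mean of the two quotients, 0.257, as the swap quotient S, [J][Q]/([D][D]) at level rates, a disproportionation constant of D.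

Your call? The asked flask is north itself, so it stays at those means.

The forecast agrees: forward and back rates have come level, 41.1% reacted, D 35.4%, Q 5.4%. Its ground: “The two runs agree, so this is equilibrium”.

    Q + G ⇌ E + X (K = 0.640, k = 47.0 M⁻¹ h⁻¹)
    D + G ⇌ E + Q (K = 2.10, k = 190 M⁻¹ h⁻¹)
    J + G ⇌ E + D (K = 8.30, k = 93.0 M⁻¹ h⁻¹)

The flask gives forward and back rates have come level, with 40.8% reacted, D 35.3% and Q 5.32%. Its largest change over the second half of the time is 0 points. With the flask's J 59.2% and D 35.3%, S puts Q at 5.41%.

A neighbour flask charged with 0.10 M of G ends with J 12.5% and D 42.2%. There S gives Q 36.6%, and the computed Q is 36.0%.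

The runs come from a simulation with constants of no real substance, and the scatter is random.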